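A pitfall in a two-step flask is to start the intermediate's clock at zero, although the intermediate is born from the substrate during the run and later portions spend less time exposed to the catalyst.

in all of them: substrate 0.94 M
- Sunday's: catalyst 28 mM; temperature 80 °C; run made earlier
- violet: catalyst 19 mM; temperature 80 °C; time 8.0 min
- grey: catalyst 19 mM; temperature 50 °C; time 8.0 min
- red: catalyst 19 mM; temperature 20 °C; time 8.0 min

Sunday's run (percent of the substrate charged)

| time / s | intermediate / % | target / % |
|---|---|---|
| 10.0 | 3.6 | 96.2 |
| 12.0 | 2.2 | 98.2 |
| 20.0 | 0.2 | 99.5 |
| 25.0 | 0 | 99.6 |
| 40.0 | 0 | 99.9 |
| 60.0 | 0 | 99.8 |
| 90.0 | 0 | 100.5 |

(each reading ± 0.3 percentage points)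

- reactions considered so far: substrate -> intermediate; catalyst + intermediate -> catalyst + target
- the earlier runs do not show what temperature does; that part of a forecast is a guess
- no earlier run changes the charge of catalyst; that part of a forecast is a guess

- the best flask by amount of intermediate, in percent of the substrate charged; "all alike" if 1.5 percentage points covers them all (violet / grey / red / all alike)
- amount of intermediate at the end, in percent of the substrate charged, violet
- amount of intermediate at the end, in percent of the substrate charged, grey
- amount of intermediate at the end, in percent of the substrate charged, red

In Sunday's run the intermediate falls from 3.6% at 10.0 s to 2.2% at 12.0 s, a rough reading of 0.246 /s at these small amounts. The catalyst is returned by the step, so on the reactions considered, and as a guess since no run varies the charge, this pseudo-first-order constant scales with the catalyst, and violet's 19 mM gives the intermediate a lifetime of 5.98 s. Violet's time then holds 80.2 lifetimes; this number of lifetimes in the flask's time is the lifetime count.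

No run shows temperature, so the reckoning here guesses one halving of the rate per 10 degrees. Grey then has 3 halvings and a count of 10.0, and red has 6 and a count of 1.25.

Two extreme versions of red can be solved at once. If the whole charge becomes intermediate at the start, 28.6% survives; if it appears at the last moment, 100 percent survives. Once the substrate is used up, red at this count lies between them. Sunday's balance at 10.0 s is 99.8%, which as a reading puts the substrate under about 1 percent and its lifetime at 80 °C under 2.17 s, shorter than the lifetime of the intermediate in violet at the same temperature. Birth is therefore late on average by less than 0.363 of a lifetime, and a late birth of that size raises the survivors by the factor one over one minus that share, so if both steps slow alike, the reckoning here places red between 28.6% and 44.8%.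

The forecast named red as best, with 0% in violet, 0.3% in grey and 20% in red, adding: “A slower first step could shift this either way”. The flasks give 0% in violet, 0% in grey and 31.4% in red.

    substrate → intermediate (k = 0.0110 /s, Ea = 84.0 kJ/mol)
    catalyst + intermediate → catalyst + target (k = 0.160 /M/s, Ea = 62.0 kJ/mol)
    (constants at 20 °C)

In red the substrate's half-life of 1.1 min is shorter than the 3.80 min half-life of the flask's slowest mode as it stands at 8.00 min, and the intermediate is made 4.06 times faster than it is used up at 1.04 min, while at 8.00 min its making is 0.0589 of its use. The constants give red a lifetime count of 1.46, and birth at the start at that count leaves 23.2%, less than the 31.4% in red. Grey, at its reckoned count of 10.0, holds 0%.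

The earlier runs and the new flask are calculated from invented constants; scatter was added.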